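## Analysis of the target

Compound numbers refer to the compound list after the steps.

- Target 15 is an achiral depside: two benzene rings joined by an aryl ester, C7(=O)–O, between C1 of ring A and the oxygen on C4' of ring B. There is no stereocentre, so the task is one of substitution pattern and chemoselectivity.
- Ring A (C1–C6) carries C7 on C1, methoxy groups on C2 and C4, a hydroxymethyl group on C3, hydrogen on C5 and a methyl group on C6. Ring B (C1'–C6') is a salicylic acid with the carboxyl on C1', a free hydroxyl on C2', methyl groups on C3' and C6', and the ester oxygen on C4'.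
- Three groups are sensitive. The aryl ester is cleaved by hydroxide or alkoxide. The C3 benzylic alcohol, flanked by two methoxy groups, ionizes in acid and is easily hydrogenolysed. The ring B acid is a β-resorcylic-type acid that loses CO2 when heated.
- The difficulty is threefold. C7 sits between the C2 methoxy and the C6 methyl group, so acylation of a phenol by a ring A acid derivative is slow. Ring B offers two hydroxyls. The end game must free the carboxyl without base, without hydrogen, and without strong acid acting on the benzylic alcohol.
- The plan rests on one feature: ring A without C7, with C3 at the aldehyde level, is aldehyde 4, which has a mirror plane through C3 and C6. C1 and C5 are therefore the same position, a single halogenation marks C1 without ambiguity, and C7 can enter as carbon monoxide 10 between C1 and the C4' oxygen.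
- Carrying the C3 carbon as an aldehyde serves three purposes: it can be placed between the methoxy groups by directed lithiation, it tolerates the acid that later frees the ring B carboxyl, and, being meta to C1, it cannot lactonize onto C7.

## Retrosynthetic reasoning

**15 from 14.** The C3 hydroxymethyl group is traced back to the formyl group of 14. The benzylic alcohol is the most fragile group, so it is made last, by hydride reduction of the only aldehyde. The forward step must leave the crowded aryl ester and the carboxyl untouched.

**14 from 13.** The C1' carboxyl is masked as the tert-butyl ester of 13, and the O–C(CH3)3 bond is the one cut. This mask survives an amine base and a palladium catalyst at elevated temperature. It leaves under anhydrous acid as a volatile alkene, with no nucleophile that could open the depside and no hydrogen that could touch the aldehyde. The aldehyde, unlike the alcohol, tolerates that acid, which fixes the order of the last two steps.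

**13 from 5, 9 and 10.** Both bonds to C7 are cut: C1–C7 and C7–O(C4'). Cutting only C7–O would require a preformed, di-ortho-substituted ring A carboxylic acid, with extra steps to install it and a slow acylation. Cutting on both sides reduces ring A to aryl iodide 5, brings C7 in as carbon monoxide 10, and lets an aroylpalladium species act as the acyl donor toward phenol 9. The forward reaction must achieve oxidative addition at a crowded C–I bond, CO insertion, and C–O bond formation at the 4-hydroxyl of 9 rather than the 2-hydroxyl.

**5 from 4.** The C1–I bond is cut. In 4 the two free ring positions are equivalent and each is ortho to one methoxy group, para to the other and meta to the formyl group. Electrophilic iodination can therefore give only one monoiodide.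

**4 from 1.** The bond between C3 and the formyl carbon is cut. In 1 the hydrogen between the two methoxy groups is the most acidic ring hydrogen, so directed lithiation followed by a formamide electrophile places the carbon exactly there. Electrophilic formylation would attack the other ring positions instead.

**9 from 8 from 6.** The ester alkyl group on ring B is exchanged. The methyl ester of 6 cannot be carried to the end, because its removal would need nucleophiles that also cleave the depside. It is therefore cleaved at the acyl–oxygen bond to acid 8, and the carboxylate is then alkylated with a tert-butyl cation donor to give 9.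

## Alternatives that were turned down

**Alternative 1:** ring A built from acyclic esters.
- Disconnection: C1–C6 and C3–C4 of ring A are cut, leading back to tert-butyl 3-oxobutanoate A1 and ethyl (E)-but-2-enoate A2.
- Forward key step: under an alkoxide base the enolate of A1 adds to the β-carbon of A2 (Michael addition). The methyl ketone enolate of the adduct then closes onto the ethyl ester in a Claisen-type condensation, giving racemic trans dione ester A3.
- For it: bulk starting materials, no transition metal and no toxic gas. C7 is present from the start at the carboxyl level, and the oxygens on C2 and C4 and the methyl on C6 are fixed by connectivity.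
- Against it: A3 is far from ring A. It must be dehydrogenated to the arene, formylated at C3 in competition with C5, O-methylated twice (the C2 hydroxyl is chelated) and freed from its tert-butyl group. After all that, the ester bond to 9 must still be made from a di-ortho-substituted benzoic acid, which is the problem the plan set out to avoid. Two stereocentres are created only to be erased.
- Comparison: on cost of goods, scalability and avoidance of CO the alternative is stronger. The chosen route offers instead an arene 1 that already holds the ring, two steps to 5 with regiochemistry settled by symmetry, and formation of C1–C7 and C7–O in one operation.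

**Alternative 2:** ring A grown on the ring B ester by benzannulation.
- Disconnection: C2–C3, C4–C5 and C1–C2 are cut. The precursors are diazo ketone A4, in which the ring B phenol is already esterified with the future C7, and ynol ether A5.
- Forward key step: irradiation of A4 induces a Wolff rearrangement. The ketene so formed adds to A5 in a [2+2] sense, and four-electron ring opening, six-electron ring closure and tautomerization follow (Danheiser benzannulation), giving phenol A6.
- For it: the aryl ester is made at an unhindered enoate stage, so the crowded acylation is avoided as well as in the chosen plan. All five ring A substituents are placed by the mechanism, and C3 arrives at the alcohol oxidation level.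
- Against it: A4 combines a diazo ketone, an electron-poor alkene and an activated aryl ester in one molecule and needs several steps of its own. A5 is a sensitive ynol ether. A6 still needs methylation of the chelated C2 hydroxyl, desilylation and double debenzylation, and that hydrogenolysis threatens the electron-rich benzylic alcohol.
- Comparison: regiocontrol is equally secure (mechanism there, symmetry here), and the alternative is stronger in needing no metal-catalysed coupling at a hindered centre. The chosen route offers a much shorter access to ring A, one protecting group instead of three, and a deprotection that is not reductive.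

**Alternative 3:** ring B built by cycloaddition and cycloreversion.
- Disconnection: C1'–C2' and C5'–C6' are cut. The precursors are dienyl ester A7, a silyloxy cyclohexadiene whose second enol oxygen carries the ring A acyl group, and alkynoate A8.
- Forward key step: heating A7 with A8 gives a bicyclo[2.2.2]octadiene by Diels–Alder addition. This loses its two-carbon bridge by retro-Diels–Alder reaction (Alder–Rickert sequence) to give arene A9.
- For it: the two ring B oxygens are told apart by construction, aroyl on the C4' oxygen and silyl on the C2' oxygen, so no selectivity between hydroxyls is needed. In this respect it is stronger than the chosen plan. Its final deprotections (fluoride, allyl transfer with a zerovalent palladium catalyst) are neither acidic nor reductive.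
- Against it: ring B with all its substituents is on the shelf as 6, so the key step is spent on a solved problem. A7 still requires a ring A carboxylic acid with C7 in place and its O-acylation onto an enolate, with a hindered acyl group and competing C-acylation. A7 is itself an acyl donor that must survive the high temperature of the cycloaddition. Three protecting groups are needed.
- Comparison: the chosen route relies on the hydrogen bond and crowding of the 2-hydroxyl for site selectivity and carries the benzylic carbon as an aldehyde. In exchange it is shorter, convergent, and uses both rings as purchased.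

Key step: step 5

## Route

Assumption: 1, 6 and 10 are purchasable; ring A is numbered C1–C6 with C7 the ester carbonyl on C1, ring B C1'–C6' with the carboxyl on C1'.

Step 1
Reactants: 1 3,5-dimethoxytoluene
Product: 4 2,6-dimethoxy-4-methylbenzaldehyde, via (2,6-dimethoxy-4-methylphenyl)lithium 2 (not isolated), via lithium hemiaminal alkoxide 3 (not isolated)
Conditions: n-BuLi, TMEDA, THF, 0 °C to rt; DMF, 0 °C; 1 M HCl
Reagents that add atoms: N,N-dimethylformamide, CN(C)C=O
Why: Directed ortho-lithiation removes the ring hydrogen flanked by both methoxy groups, the most acidic and best coordinated site, to give 2; formylation with DMF gives the tetrahedral adduct 3, which collapses to 4 on acidic work-up.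

Step 2
Reactants: 4 2,6-dimethoxy-4-methylbenzaldehyde
Product: 5 3-iodo-2,6-dimethoxy-4-methylbenzaldehyde
Conditions: NIS (1.05 equiv), TFA (cat.), MeCN, rt, dark
Reagents that add atoms: N-iodosuccinimide, O=C1CCC(=O)N1I
Why: Electrophilic aromatic iodination; the two free positions of 4 are equivalent by symmetry and each is ortho/para to the methoxy groups and meta to the formyl group, so only one monoiodide can form, and the first iodine twists the neighbouring methoxy group and slows a second substitution.

Step 3
Reactants: 6 methyl 2,4-dihydroxy-3,6-dimethylbenzoate
Product: 8 2,4-dihydroxy-3,6-dimethylbenzoic acid, via 2,4-dihydroxy-3,6-dimethylbenzoylium hydrogen sulfate 7 (not isolated)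
Conditions: conc. H2SO4, 0 °C to rt; poured onto ice, filtered cold
Reagents that add atoms: water, O
Why: Unimolecular acyl–oxygen cleavage (A_AC1 ester hydrolysis): the di-ortho-substituted ester resists hydroxide, but in concentrated H2SO4 it ionizes to acylium ion 7, stabilized by the ortho and para hydroxyls, and ice water captures it as acid 8, which is kept cold because it decarboxylates on heating.

Step 4
Reactants: 8 2,4-dihydroxy-3,6-dimethylbenzoic acid
Product: 9 tert-butyl 2,4-dihydroxy-3,6-dimethylbenzoate
Conditions: tert-butyl 2,2,2-trichloroacetimidate (2 equiv), CH2Cl2/THF, rt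
Reagents that add atoms: tert-butyl 2,2,2-trichloroacetimidate, CC(C)(C)OC(=N)C(Cl)(Cl)Cl
Why: Trichloroacetimidate O-alkylation of a carboxylic acid: the acid itself protonates the imidate, which collapses to a tert-butyl cation/carboxylate ion pair and trichloroacetamide; the phenols are too weakly acidic to activate the reagent and stay free.

Step 5
Reactants: 5 3-iodo-2,6-dimethoxy-4-methylbenzaldehyde; 9 tert-butyl 2,4-dihydroxy-3,6-dimethylbenzoate; 10 carbon monoxide
Product: 13 tert-butyl 4-[(3-formyl-2,4-dimethoxy-6-methylbenzoyl)oxy]-2-hydroxy-3,6-dimethylbenzoate, via arylpalladium iodide Xantphos complex 11 (not isolated), via aroylpalladium iodide Xantphos complex 12 (not isolated)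
Conditions: Pd(OAc)2 (5 mol %), Xantphos (6 mol %), Et3N (3 equiv), CO (1 atm), toluene, 90 °C
Reagents that add atoms: none
Why: Pd(OAc)2 is reduced in situ to zerovalent palladium, which adds oxidatively to the C1–I bond of 5 to give 11; CO 10 coordinates and the aryl group migrates onto it to give aroyl complex 12, a step that relieves the crowding around C1. Triethylamine converts the 4-hydroxyl of 9 into its phenoxide, which replaces iodide on divalent palladium, and C–O reductive elimination, favoured by the wide bite angle of Xantphos, releases 13 and zerovalent palladium. The closest known reaction type is the palladium-catalysed alkoxy- and aryloxycarbonylation of aryl halides (Heck carbonylation) at atmospheric CO pressure. No ring closes and no stereocentre forms. Site selectivity on ring B is required and should come from the substrate: the 2-hydroxyl of 9 is held in a hydrogen bond to the ester carbonyl and is flanked by the C3' methyl and the tert-butyl ester, whereas the 4-hydroxyl is more acidic and has a free neighbour. On ring A the aldehyde does not react with the acylpalladium and, being meta to C1, cannot trap it intramolecularly. The aroylpalladium is a far better acyl donor than an activated derivative of a hindered acid, which is why the two ortho substituents should be tolerated.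

Step 6
Reactants: 13 tert-butyl 4-[(3-formyl-2,4-dimethoxy-6-methylbenzoyl)oxy]-2-hydroxy-3,6-dimethylbenzoate
Product: 14 4-[(3-formyl-2,4-dimethoxy-6-methylbenzoyl)oxy]-2-hydroxy-3,6-dimethylbenzoic acid
Conditions: TFA/CH2Cl2 (1:3), 0 °C to rt; evaporation from toluene
Reagents that add atoms: none
Why: Acidolysis of a tert-butyl ester by alkyl–oxygen cleavage with loss of 2-methylpropene; the aryl ester, the ethers and the aldehyde are inert to anhydrous acid, and the only free ring positions (C5 and C5') are each flanked by two substituents, so ring tert-butylation is blocked; the step precedes the reduction because the benzylic alcohol would not survive it.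

Step 7
Reactants: 14 4-[(3-formyl-2,4-dimethoxy-6-methylbenzoyl)oxy]-2-hydroxy-3,6-dimethylbenzoic acid
Product: 15 2-hydroxy-4-{[3-(hydroxymethyl)-2,4-dimethoxy-6-methylbenzoyl]oxy}-3,6-dimethylbenzoic acid
Conditions: NaBH4 (3 equiv), THF/EtOH (5:1), 0 °C; 1 M HCl to pH 3–4, 0 °C
Reagents that add atoms: none
Why: Borohydride reduction of an aryl aldehyde; the carboxyl is present as its unreactive carboxylate and the di-ortho-substituted aryl ester is too hindered to be reduced or transesterified at 0 °C, while cold acidification to only pH 3–4 avoids ionizing the 2,6-dimethoxybenzylic alcohol.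

## Compound list

1 | 3,5-dimethoxytoluene | COc1cc(C)cc(OC)c1 | starting material
2 | (2,6-dimethoxy-4-methylphenyl)lithium | [Li]c1c(OC)cc(C)cc1OC | intermediate
3 | lithium (dimethylamino)(2,6-dimethoxy-4-methylphenyl)methanolate (racemic) | [Li+].[O-]C(N(C)C)c1c(OC)cc(C)cc1OC | intermediate
4 | 2,6-dimethoxy-4-methylbenzaldehyde | COc1cc(C)cc(OC)c1C=O | intermediate
5 | 3-iodo-2,6-dimethoxy-4-methylbenzaldehyde | COc1cc(C)c(I)c(OC)c1C=O | intermediate
6 | methyl 2,4-dihydroxy-3,6-dimethylbenzoate | COC(=O)c1c(C)cc(O)c(C)c1O | starting material
7 | 2,4-dihydroxy-3,6-dimethylbenzoylium hydrogen sulfate | Cc1cc(O)c(C)c(O)c1C#[O+].OS(=O)(=O)[O-] | intermediate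
8 | 2,4-dihydroxy-3,6-dimethylbenzoic acid | Cc1cc(O)c(C)c(O)c1C(=O)O | intermediate
9 | tert-butyl 2,4-dihydroxy-3,6-dimethylbenzoate | Cc1cc(O)c(C)c(O)c1C(=O)OC(C)(C)C | intermediate
10 | carbon monoxide | [C-]#[O+] | starting material
11 | iodo(3-formyl-2,4-dimethoxy-6-methylphenyl)palladium Xantphos complex, PdI(C10H11O3)(Xantphos) | CC1(C)c2cccc3c2Oc2c1cccc2[P+](c1ccccc1)(c1ccccc1)[Pd-2](I)(c1c(C)cc(OC)c(C=O)c1OC)[P+]3(c1ccccc1)c1ccccc1 | intermediate
12 | iodo(3-formyl-2,4-dimethoxy-6-methylbenzoyl)palladium Xantphos complex, PdI(C11H11O4)(Xantphos) | CC1(C)c2cccc3c2Oc2c1cccc2[P+](c1ccccc1)(c1ccccc1)[Pd-2](I)(C(=O)c1c(C)cc(OC)c(C=O)c1OC)[P+]3(c1ccccc1)c1ccccc1 | intermediate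
13 | tert-butyl 4-[(3-formyl-2,4-dimethoxy-6-methylbenzoyl)oxy]-2-hydroxy-3,6-dimethylbenzoate | COc1cc(C)c(C(=O)Oc2cc(C)c(C(=O)OC(C)(C)C)c(O)c2C)c(OC)c1C=O | intermediate
14 | 4-[(3-formyl-2,4-dimethoxy-6-methylbenzoyl)oxy]-2-hydroxy-3,6-dimethylbenzoic acid | COc1cc(C)c(C(=O)Oc2cc(C)c(C(=O)O)c(O)c2C)c(OC)c1C=O | intermediate
15 | 2-hydroxy-4-{[3-(hydroxymethyl)-2,4-dimethoxy-6-methylbenzoyl]oxy}-3,6-dimethylbenzoic acid | COc1cc(C)c(C(=O)Oc2cc(C)c(C(=O)O)c(O)c2C)c(OC)c1CO | target

## Step count and least certain steps

Total: 7 steps. Longest linear sequence: 5 steps (steps 1, 2, 5, 6, 7; the ring B branch through steps 3, 4, 5, 6, 7 is equally long).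

**Step 5 (key step).** The most likely failure is slow oxidative addition of zerovalent palladium into the C1–I bond, which lies between a methoxy and a methyl group. Reduction of the arylpalladium species by the amine (hydrodeiodination) or decay of the catalyst could then outrun productive turnover. A second, smaller risk is acylation of the chelated 2-hydroxyl once the 4-hydroxyl has reacted. The fallback separates the two bond formations and uses no palladium. From 5, the aldehyde would be masked with ethane-1,2-diol (p-TsOH, toluene, water removal) as 2-(3-iodo-2,6-dimethoxy-4-methylphenyl)-1,3-dioxolane F1. Iodine–lithium exchange (n-BuLi, THF, −78 °C), quenching with CO2 and work-up with aqueous HCl, which also hydrolyses the acetal, would give 3-formyl-2,4-dimethoxy-6-methylbenzoic acid F2. Oxalyl chloride with catalytic DMF would convert it into 3-formyl-2,4-dimethoxy-6-methylbenzoyl chloride F3. This would acylate the 4-hydroxyl of 9 (Et3N, DMAP, CH2Cl2), and the route is rejoined at 13.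

**Step 3.** The most likely failure is sulfonation of the electron-rich ring at C5 in concentrated H2SO4, or loss of CO2 from 8 during the quench and drying. The fallback removes both free hydroxyls before the ester is opened. From 6, double O-benzylation (BnBr, K2CO3, DMF, 70 °C) would give methyl 2,4-bis(benzyloxy)-3,6-dimethylbenzoate F4. Without phenoxide deactivation this could be saponified (KOH, DMSO/H2O, 90 °C) to 2,4-bis(benzyloxy)-3,6-dimethylbenzoic acid F5, an acid that does not decarboxylate. tert-Butyl 2,2,2-trichloroacetimidate would give tert-butyl 2,4-bis(benzyloxy)-3,6-dimethylbenzoate F6, and hydrogenolysis (H2, Pd/C, EtOAc) would return to the route at 9, bypassing 8 and the free-phenol tert-butylation of step 4 as well.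

**Step 7.** The most likely failure is cleavage of the aryl ester by alkoxide formed under the basic reduction conditions, or ionization of the new benzylic alcohol during acidification, leading to oligomers. The fallback changes the ring B protecting group so that the aldehyde is reduced on a neutral ester and the acid is freed last without acid or base. From 8, Mitsunobu esterification with 2-(trimethylsilyl)ethanol (PPh3, DIAD, THF, 0 °C) would give 2-(trimethylsilyl)ethyl 2,4-dihydroxy-3,6-dimethylbenzoate F7. Carbonylative coupling of F7 with 5 and 10 under the conditions of step 5 would give 2-(trimethylsilyl)ethyl 4-[(3-formyl-2,4-dimethoxy-6-methylbenzoyl)oxy]-2-hydroxy-3,6-dimethylbenzoate F8. NaBH4 (THF/EtOH, 0 °C) would reduce it to 2-(trimethylsilyl)ethyl 2-hydroxy-4-{[3-(hydroxymethyl)-2,4-dimethoxy-6-methylbenzoyl]oxy}-3,6-dimethylbenzoate F9. Fluoride-induced fragmentation of the silylethyl ester (Bu4NF buffered with AcOH, THF, 0 °C to rt) would give the target 15 directly, so steps 6 and 7 are both replaced.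

**Step 2.** The most likely failure is incomplete iodination. The formyl group lowers the nucleophilicity of the ring, the site lies between a methoxy and a methyl group, and the acid that activates the iodine source also promotes protodeiodination. Forcing the reaction invites a second iodination at the other equivalent position. The fallback uses a stronger, irreversible electrophile and a different halide in the key step. From 4, NBS (MeCN, 0 °C to rt) would give 3-bromo-2,6-dimethoxy-4-methylbenzaldehyde F10. This would be coupled with 9 and 10 under the Pd(OAc)2/Xantphos conditions of step 5 at a somewhat higher temperature, a system that also accepts aryl bromides, and the route is rejoined at 13.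

## Further compounds

F1 | step 5 | 2-(3-iodo-2,6-dimethoxy-4-methylphenyl)-1,3-dioxolane | COc1cc(C)c(I)c(OC)c1C1OCCO1
F2 | step 5 | 3-formyl-2,4-dimethoxy-6-methylbenzoic acid | COc1cc(C)c(C(=O)O)c(OC)c1C=O
F3 | step 5 | 3-formyl-2,4-dimethoxy-6-methylbenzoyl chloride | COc1cc(C)c(C(=O)Cl)c(OC)c1C=O
F4 | step 3 | methyl 2,4-bis(benzyloxy)-3,6-dimethylbenzoate | COC(=O)c1c(C)cc(OCc2ccccc2)c(C)c1OCc1ccccc1
F5 | step 3 | 2,4-bis(benzyloxy)-3,6-dimethylbenzoic acid | Cc1cc(OCc2ccccc2)c(C)c(OCc2ccccc2)c1C(=O)O
F6 | step 3 | tert-butyl 2,4-bis(benzyloxy)-3,6-dimethylbenzoate | Cc1cc(OCc2ccccc2)c(C)c(OCc2ccccc2)c1C(=O)OC(C)(C)C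
F7 | step 7 | 2-(trimethylsilyl)ethyl 2,4-dihydroxy-3,6-dimethylbenzoate | Cc1cc(O)c(C)c(O)c1C(=O)OCC[Si](C)(C)C
F8 | step 7 | 2-(trimethylsilyl)ethyl 4-[(3-formyl-2,4-dimethoxy-6-methylbenzoyl)oxy]-2-hydroxy-3,6-dimethylbenzoate | COc1cc(C)c(C(=O)Oc2cc(C)c(C(=O)OCC[Si](C)(C)C)c(O)c2C)c(OC)c1C=O
F9 | step 7 | 2-(trimethylsilyl)ethyl 2-hydroxy-4-{[3-(hydroxymethyl)-2,4-dimethoxy-6-methylbenzoyl]oxy}-3,6-dimethylbenzoate | COc1cc(C)c(C(=O)Oc2cc(C)c(C(=O)OCC[Si](C)(C)C)c(O)c2C)c(OC)c1CO
F10 | step 2 | 3-bromo-2,6-dimethoxy-4-methylbenzaldehyde | COc1cc(C)c(Br)c(OC)c1C=O
A1 | alternative 1 | tert-butyl 3-oxobutanoate | CC(=O)CC(=O)OC(C)(C)C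
A2 | alternative 1 | ethyl (E)-but-2-enoate | C/C=C/C(=O)OCC
A3 | alternative 1 | racemic tert-butyl trans-6-methyl-2,4-dioxocyclohexane-1-carboxylate | C[C@@H]1CC(=O)CC(=O)[C@H]1C(=O)OC(C)(C)C
A4 | alternative 2 | benzyl 2-(benzyloxy)-4-{[(2E)-5-diazo-3-methyl-4-oxopent-2-enoyl]oxy}-3,6-dimethylbenzoate | [N-]=[N+]=CC(=O)/C(C)=C/C(=O)Oc1cc(C)c(C(=O)OCc2ccccc2)c(OCc2ccccc2)c1C
A5 | alternative 2 | [(3-methoxyprop-2-yn-1-yl)oxy]tri(propan-2-yl)silane | COC#CCO[Si](C(C)C)(C(C)C)C(C)C
A6 | alternative 2 | benzyl 2-(benzyloxy)-4-[(2-hydroxy-4-methoxy-6-methyl-3-{[(triisopropylsilyl)oxy]methyl}benzoyl)oxy]-3,6-dimethylbenzoate | COc1cc(C)c(C(=O)Oc2cc(C)c(C(=O)OCc3ccccc3)c(OCc3ccccc3)c2C)c(O)c1CO[Si](C(C)C)(C(C)C)C(C)C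
A7 | alternative 3 | 5-[(tert-butyldimethylsilyl)oxy]-6-methylcyclohexa-1,5-dien-1-yl 2,4-dimethoxy-6-methyl-3-{[(triisopropylsilyl)oxy]methyl}benzoate | CC1=C(O[Si](C)(C)C(C)(C)C)CCC=C1OC(=O)c1c(C)cc(OC)c(CO[Si](C(C)C)(C(C)C)C(C)C)c1OC
A8 | alternative 3 | prop-2-en-1-yl but-2-ynoate | CC#CC(=O)OCC=C
A9 | alternative 3 | allyl 2-[(tert-butyldimethylsilyl)oxy]-4-[(2,4-dimethoxy-6-methyl-3-{[(triisopropylsilyl)oxy]methyl}benzoyl)oxy]-3,6-dimethylbenzoate | C=CCOC(=O)c1c(C)cc(OC(=O)c2c(C)cc(OC)c(CO[Si](C(C)C)(C(C)C)C(C)C)c2OC)c(C)c1O[Si](C)(C)C(C)(C)C
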